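**Numbering used below.** Ring B (cyclohexanone): C1 (C=O), C2 (CHMe), C3 (quaternary, carries CH3 and the chain), C4 (CHMe), C5, C6. Chain, counted from ring B: C1' (CH2 on C3), C2' (CHOH), C3' (=C–CH3), C4' (=CH), C5' (CH2 on the quinone). Ring A (quinone): C1q (C=O next to C6q–CH3), C2q (C–OH), C3q (carries the chain), C4q (C=O), C5q (C–Cl), C6q (C–CH3). The target is (2S,3S,4S) in ring B, (2'S), and E at C3'=C4'.

## The problem

The skeleton joins a fully substituted hydroxy-chloro-methyl-p-quinone (ring A) to a 2,3,4-trimethylcyclohexanone (ring B) through a five-carbon chain that holds an E-trisubstituted alkene and an allylic carbinol. Ring B has three contiguous stereocentres, C2, quaternary C3 and C4, with the C1' arm cis to both secondary methyl groups, so the larger group on C3 lies on the more crowded face. C4 can control C3 and C3 can control C2, but the carbinol C2' is insulated from the ring by the C1' methylene and needs reagent control. C2 is alpha to the ketone, and because the axial arm is wedged between two cis methyl groups the natural arrangement cannot be assumed to be the thermodynamic one; C2 must be set kinetically and then kept away from enolising conditions. The feature that opens the key step is that C3 carries a two-carbon arm whose second carbon (C2') is oxygenated, while C2 lies between C3 and the carbonyl C1: if C1=O/C2–H is read as a C1=C2 double bond, the atoms C2'–C1'–C3–C2=C1 are a gamma,delta-unsaturated carbonyl array, the retron of a Claisen rearrangement in which a C1–O bond on the face of the arm delivers C1' to C3. A second feature is the local mirror plane through C3 (both CHMe groups cis to the arm, only the C1 carbonyl breaks it), which maps ring B onto meso cis-2,6-dimethylcyclohexanone 1 with its carbonyl carbon as the future C3. The hydroxyquinone (acidic, reducible, electrophilic at C5q) tolerates neither organometallic reagents nor base and must come last; the secondary allylic alcohol ionises under acid; and the C1 ketone with the C2' hydroxyl can close to a hemiketal.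

## Retrosynthesis

**C1q–O bond.** 27 is the Teuber oxidation product of resorcinol 26. In 26 the only unsubstituted ring carbon is para to one hydroxyl and ortho to the other, so only one hydroxy-p-quinone can form, and chlorine, methyl and chain fall into place without a regiochemical decision. Building ring A around the chain, or carrying a masked quinone, would cost steps and expose a chloroquinone to nucleophiles. The forward step must oxidise a phenol beside an allylic alcohol, an alkene and an epimerisable ketone; 26 itself comes from its bis-silyl ether 25.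

**C2'–C3' bond.** Cutting 25 between the carbinol carbon and the alkene gives keto aldehyde 12 and alkenyl iodide 24, two halves of eleven carbons each. One holds all ring-B stereocentres, the other the arene and the alkene geometry. A cut at C5'–C3q would send the allylic alcohol through aryl-metal chemistry; a cut at C1'–C2' would need a neopentyl nucleophile on a quaternary carbon. The forward reaction must add an alkenyl metal to an aldehyde beside a ketone, keep the E geometry, and choose the aldehyde face through a chiral ligand, because the ring stereocentres are too far away to help.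

**C1=O and C2–H.** 12 is the double oxidation product of diol 11, and 11 is traced to unsaturated ester 9. Hydroboration of C1=C2 puts oxygen on C1 and hydrogen on C2 in one syn addition, while borane also reduces the ester to the C2' alcohol. Compared with methylating a C1 enolate at C2, this brings in hydrogen rather than carbon from the open ring face, so the C2 methyl is pushed to the side of the arm. It is a kinetic event, which matters because C2 cannot be safely corrected later. 9 has one stereocentre and two oxygen functions fewer than 12.

**C3–C1' bond (key disconnection).** In 9 the arm on C3 and the C1=C2 bond form a gamma,delta-unsaturated ester. The Claisen transform breaks C3–C1' and returns the oxygen to C1, giving allylic alcohol 7 (rearranging through ketene acetal 8). This removes the quaternary stereocentre: 7 has a tetrasubstituted alkene and only two stereocentres, the C1 carbinol and C4, and C1 is easy to set by catalytic reduction. The neighbouring cut, C3–CH3 by conjugate addition, must bring the last group to C3 under steric control by C4; here the arm is tied to the C1 oxygen and cannot reach the wrong face. The forward step needs the cis relation of C1–O and the C4 methyl, and a rearrangement faster than ionisation.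

**Ring B from a meso ketone.** 7 is the reagent-controlled reduction product of enone 6. 6 is enone 4 with one more methyl group: 1,2-addition of methyl gives tertiary alcohol 5, and oxidative 1,3-transposition moves the oxygen to the future C1, so the carbonyl carbon of 4 ends as C3. 4 is the dehydrogenation product of silyl enol ether 3, which arises (through lithium enolate 2) from meso ketone 1 by removal of one of two enantiotopic alpha-protons with a chiral lithium amide. The two CHMe carbons of 1 are C2 and C4; the desymmetrisation decides which stays a stereocentre (C4) and which flank will carry the ketone. One reagent-controlled event fixes C4, and C1, C3 and C2 follow from it in turn.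

**Aryl–C5' bond.** 24 is the silyl ether of resorcinol 23, which comes from bis-acetal 22. 22 is cut at the aryl–CH2 bond into arene 15 (lithiated to 20, transmetalated to 21) and allylic bromide 19; metalation between two acetal oxygens is the regiochemically safe way to reach that position. 15 comes from orcinol 13 through chloride 14. 19 comes from but-2-yn-1-ol 16 by syn-hydrozirconation and iodination (through 17 to 18) and bromination, which fixes the E geometry before the fragments meet.

## Roads not taken

**Alternative 1:** the most obvious plan cuts the two methyl groups at C3 and C2 of ring B.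
- Forward key step: conjugate addition of a methylcopper reagent to (S)-4-methyl-3-(prop-2-en-1-yl)cyclohex-2-en-1-one A1, anti to the C4 methyl group, with capture of the enolate by a methyl halide, then ozonolysis to 12.
- The facial logic at C3 is sound. At C2, however, the incoming group is carbon and enters anti to the arm, so the expected product is the C2 epimer (2R,3S,4S)-2,3,4-trimethyl-3-(prop-2-en-1-yl)cyclohexan-1-one A2.
- Repair by equilibration is unsafe, because in the natural isomer the axial arm is held between two cis methyl groups.
- The chosen plan uses the same face preference to bring in hydrogen at C2, delivers the arm to C3 intramolecularly, and draws its chirality from a meso compound rather than from an enantioenriched 4-methylcyclohexenone that needs two more steps to reach A1.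

**Alternative 2:** close ring A between two halves.
- Forward key step: a squarate-derived cyclobutenedione A3 carrying the complete chain (C2' as silyl ether, C1 ketone as dioxolane) would take up a chloro-substituted propenyllithium at the carbonyl next to the alkoxy carbon to give 4-hydroxycyclobutenone A4. Thermal ring opening and 6π closure (Moore-type rearrangement), oxidation and cleavage of the vinylogous ester would end at 27.
- This solves a problem the target does not pose: the substitution pattern of ring A follows for free from orcinol and a Teuber oxidation.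
- It would add protection of ketone and carbinol, a thermolysis above 100 °C with an allylic silyl ether on board, and a final hydrolysis next to a chloroquinone carbon that is itself open to addition–elimination.

**Alternative 3:** use the latent hemiketal to relay stereochemistry from ring B to C2'.
- Forward key step: 12 would be closed with methanol to the bicyclic acetal 1,3-dimethoxy-5,6,9-trimethyl-2-oxabicyclo[3.3.1]nonane A5. Lewis-acid ionisation at the former aldehyde carbon would let 24, after iodine–metal exchange, attack from the exo face (the endo face looks at C5 and C6 of ring B), giving bicyclic ketal A6 with the S configuration at C2'. Mild aqueous acid would open A6 to 25.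
- The union would be substrate-controlled. But the ketal carbon (the former C1) ionises more easily than the acetal carbon, which opens the bicycle and leads to an acyclic pathway with no facial bias.
- It also costs two more steps. The chosen plan keeps the ligand-controlled coupling.

Key step: step 6

Assumption: commercial 2,6-dimethylcyclohexanone is enriched to the cis (meso) isomer 1 by base equilibration and distillation before use, and the hand of the chiral lithium amide (step 1), of the oxazaborolidine (step 5) and of the chromium ligand (step 16) is written as expected from their usual models and would be inverted if the observed sense were opposite.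

## Route

Step 1
Reactants: 1 cis-2,6-dimethylcyclohexan-1-one (meso)
Product: 3 (S)-[(2,6-dimethylcyclohex-1-en-1-yl)oxy]trimethylsilane, via lithium enolate 2 (not isolated)
Conditions: (S,S)-[PhCH(Me)]2NLi, LiCl, TMSCl, THF, −100 °C
Reagents that add atoms: chlorotrimethylsilane, C[Si](C)(C)Cl
Why: Enantioselective deprotonation (desymmetrisation) of a meso ketone by a chiral lithium amide with in situ silyl quench; the base should remove the alpha-proton at the R-configured carbon, so that the other CHMe carbon (the future C4) remains as the S stereocentre of 3.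

Step 2
Reactants: 3 (S)-[(2,6-dimethylcyclohex-1-en-1-yl)oxy]trimethylsilane
Product: 4 (S)-2,6-dimethylcyclohex-2-en-1-one
Conditions: Pd(OAc)2 (cat.), O2, DMSO, rt
Reagents that add atoms: none
Why: Saegusa–Ito oxidation: divalent palladium binds the enol ether carbon and beta-hydride elimination into the ring gives the conjugated enone; the medium is neutral, so the alpha-stereocentre should not epimerise.

Step 3
Reactants: 4 (S)-2,6-dimethylcyclohex-2-en-1-one
Product: 5 (1S,6S)-1,2,6-trimethylcyclohex-2-en-1-ol
Conditions: MeLi, CeCl3, THF, −78 °C
Reagents that add atoms: methyllithium, [Li]C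
Why: 1,2-Addition of an organocerium reagent, nucleophilic but hardly basic, so the enolisable C6–H (future C4) is not touched; methyl should enter anti to the neighbouring methyl group, but the new carbinol centre is erased in step 4.

Step 4
Reactants: 5 (1S,6S)-1,2,6-trimethylcyclohex-2-en-1-ol
Product: 6 (S)-2,3,4-trimethylcyclohex-2-en-1-one
Conditions: C5H5NH[CrO3Cl] (pyridinium chlorochromate), CH2Cl2, rt
Reagents that add atoms: pyridinium chlorochromate, [O-][Cr](=O)(=O)Cl.c1cc[nH+]cc1
Why: Babler–Dauben oxidative transposition: the tertiary chromate ester undergoes a [3,3] shift to the secondary allylic chromate, which is oxidised to the enone; the oxygen now sits on the future C1, the old carbonyl carbon is the methyl-bearing future C3, and the gamma-stereocentre C4 is not involved.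

Step 5
Reactants: 6 (S)-2,3,4-trimethylcyclohex-2-en-1-one
Product: 7 (1R,4S)-2,3,4-trimethylcyclohex-2-en-1-ol
Conditions: (S)-Me-CBS oxazaborolidine [(S)-1-methyl-3,3-diphenyltetrahydro-1H,3H-pyrrolo[1,2-c][1,3,2]oxazaborole] (cat.), BH3·SMe2, THF, −20 °C; MeOH
Reagents that add atoms: none
Why: Corey–Bakshi–Shibata reduction: the tetrasubstituted alkene side acts as the large group, so the catalyst should give the 1R alcohol whatever the substrate bias, which is the 1,4-cis isomer from (S)-6; the minor enantiomer of 6 left by step 1 becomes the trans diastereomer, removable by chromatography, so the step should also raise the optical purity.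

Step 6
Reactants: 7 (1R,4S)-2,3,4-trimethylcyclohex-2-en-1-ol
Product: 9 ethyl 2-[(1S,6S)-1,2,6-trimethylcyclohex-2-en-1-yl]acetate, via ketene acetal 8 (not isolated)
Conditions: MeC(OEt)3, EtCO2H (cat.), 150 °C, sealed tube
Reagents that add atoms: triethyl orthoacetate, CC(OCC)(OCC)OCC
Why: Johnson–Claisen (orthoester Claisen) rearrangement: acid-catalysed exchange of 7 into the orthoester and loss of ethanol give ketene acetal 8, whose O–C1–C2=C3 allyl unit and O–C=CH2 vinyl unit undergo a concerted suprafacial [3,3] shift that makes the C3–C1' bond while the C1–O bond breaks and the alkene moves to C1=C2. The closest known reaction type is the orthoester Claisen rearrangement of ring-substituted 2,3-dimethylcyclohex-2-en-1-ols, which builds the same kind of ring quaternary carbon from a tetrasubstituted alkene. No ring is closed. The one new stereocentre, quaternary C3, is controlled by C1: the arm can only reach the ring face that carried the oxygen, and because that oxygen is cis to the C4 methyl group the arm arrives cis to it and the C3 methyl ends up trans, as the target requires. The C1 stereocentre is consumed, so the step is a 1,3-transfer of chirality from a centre set by catalytic reduction to a quaternary carbon that has no simple direct entry. The step needs the rearrangement to outrun ionisation of the allylic C1–O bond (loss to dienes, or 1,3-return of oxygen); the weak acid, the absence of a nucleophilic solvent and the half-chair of 7, in which C1–O is pseudo-axial and the C4 methyl pseudo-equatorial so that the vinyl terminus reaches C3 without reorganising the ring, favour the [3,3] path. The product carries exactly the two-carbon arm of the target, and its C1=C2 bond is the latent ketone.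

Step 7
Reactants: 9 ethyl 2-[(1S,6S)-1,2,6-trimethylcyclohex-2-en-1-yl]acetate
Product: 11 (1S,2S,3S,4S)-3-(2-hydroxyethyl)-2,3,4-trimethylcyclohexan-1-ol, via organoborane 10 (not isolated)
Conditions: BH3·SMe2 (excess), THF, 0 °C to 65 °C; NaOH, H2O2, 0 °C
Reagents that add atoms: hydrogen peroxide, OO
Why: Hydroboration–oxidation with concurrent reduction of the ester by borane: boron goes to the less substituted C1 and hydrogen to C2 in a syn addition from the face opposite the pseudo-axial C3 arm (the other half-chair would put methyl groups on both faces), which pushes the C2 methyl cis to the arm; oxidation of the C–B bond with retention gives the C1 alcohol, whose configuration is irrelevant.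

Step 8
Reactants: 11 (1S,2S,3S,4S)-3-(2-hydroxyethyl)-2,3,4-trimethylcyclohexan-1-ol
Product: 12 2-[(1S,2S,6S)-1,2,6-trimethyl-3-oxocyclohexyl]acetaldehyde
Conditions: Dess–Martin periodinane, NaHCO3, CH2Cl2, 0 °C to rt
Reagents that add atoms: none
Why: Dess–Martin oxidation of both hydroxyl groups under buffered, non-enolising conditions, so the kinetically set C2 centre next to the new ketone is kept; the aldehyde has no alpha-stereocentre.

Step 9
Reactants: 13 orcinol (5-methylbenzene-1,3-diol)
Product: 14 4-chloro-5-methylbenzene-1,3-diol
Conditions: SO2Cl2, Et2O, 0 °C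
Reagents that add atoms: sulfuryl chloride, ClS(Cl)(=O)=O
Why: Electrophilic aromatic chlorination; the position para to one hydroxyl and ortho to the other is the most reactive, and one equivalent at low temperature should limit the 2-chloro and dichloro by-products.

Step 10
Reactants: 14 4-chloro-5-methylbenzene-1,3-diol
Product: 15 1-chloro-2,4-bis(methoxymethoxy)-6-methylbenzene
Conditions: MOMCl, iPr2NEt, CH2Cl2, 0 °C to rt
Reagents that add atoms: chloromethyl methyl ether, COCCl
Why: Acetal protection of both phenols by O-alkylation; the methoxymethyl ethers are needed as directing groups for the metalation in step 13.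

Step 11
Reactants: 16 but-2-yn-1-ol
Product: 18 (E)-3-iodobut-2-en-1-ol, via alkenylzirconocene 17 (not isolated)
Conditions: Cp2Zr(H)Cl (2.2 equiv), THF, rt; I2, 0 °C
Reagents that add atoms: iodine, II
Why: Syn-hydrozirconation of the alkyne (the first equivalent of hydride is consumed by the hydroxyl group); after equilibration zirconium should rest on the methyl-bearing carbon, away from the alkoxide end, and iodinolysis with retention gives the E-iodoalkene.

Step 12
Reactants: 18 (E)-3-iodobut-2-en-1-ol
Product: 19 (E)-1-bromo-3-iodobut-2-ene
Conditions: CBr4, PPh3, CH2Cl2, 0 °C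
Reagents that add atoms: carbon tetrabromide, BrC(Br)(Br)Br
Why: Appel bromination of a primary allylic alcohol under neutral conditions; the alkenyl iodide and the alkene geometry are untouched.

Step 13
Reactants: 15 1-chloro-2,4-bis(methoxymethoxy)-6-methylbenzene; 19 (E)-1-bromo-3-iodobut-2-ene
Product: 22 1-chloro-3-[(2E)-3-iodobut-2-en-1-yl]-2,4-bis(methoxymethoxy)-6-methylbenzene, via aryllithium 20 (not isolated), via arylcopper 21 (not isolated)
Conditions: n-BuLi, THF, 0 °C; CuI, −78 to −40 °C; 19, −78 °C to rt
Reagents that add atoms: none
Why: Directed ortho-metalation at the only position flanked by two acetal oxygens (chlorine has no ortho hydrogen, so no aryne can form), transmetalation to copper and SN2 coupling with the primary allylic bromide; attack at the gamma-carbon would create a fully substituted iodinated carbon and is disfavoured, and the organocopper reagent should not exchange with the alkenyl iodide at low temperature.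

Step 14
Reactants: 22 1-chloro-3-[(2E)-3-iodobut-2-en-1-yl]-2,4-bis(methoxymethoxy)-6-methylbenzene
Product: 23 4-chloro-2-[(2E)-3-iodobut-2-en-1-yl]-5-methylbenzene-1,3-diol
Conditions: HCl, MeOH, 40 °C
Reagents that add atoms: none
Why: Acid-catalysed transacetalisation removes both methoxymethyl groups once they have served as directing groups; the iodoalkene is a poor proton acceptor, so cyclisation of a phenol onto the alkene is not expected.

Step 15
Reactants: 23 4-chloro-2-[(2E)-3-iodobut-2-en-1-yl]-5-methylbenzene-1,3-diol
Product: 24 {[4-chloro-2-[(2E)-3-iodobut-2-en-1-yl]-5-methyl-1,3-phenylene]bis(oxy)}bis[tert-butyl(dimethyl)silane]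
Conditions: TBSCl, imidazole, DMF, rt
Reagents that add atoms: tert-butyldimethylsilyl chloride, CC(C)(C)[Si](C)(C)Cl
Why: Silylation of both phenols gives fluoride-labile ethers that survive the chromium-mediated coupling and can be removed later without acid or strong base.

Step 16
Reactants: 12 2-[(1S,2S,6S)-1,2,6-trimethyl-3-oxocyclohexyl]acetaldehyde; 24 {[4-chloro-2-[(2E)-3-iodobut-2-en-1-yl]-5-methyl-1,3-phenylene]bis(oxy)}bis[tert-butyl(dimethyl)silane]
Product: 25 (2S,3S,4S)-3-[(2S,3E)-5-{2,6-bis[(tert-butyldimethylsilyl)oxy]-3-chloro-4-methylphenyl}-2-hydroxy-3-methylpent-3-en-1-yl]-2,3,4-trimethylcyclohexan-1-one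
Conditions: CrCl2, NiCl2 (cat.), (R)-N-[2-(4-isopropyl-4,5-dihydro-1,3-oxazol-2-yl)phenyl]methanesulfonamide, Et3N, THF, rt
Reagents that add atoms: none
Why: Nozaki–Hiyama–Kishi reaction: zerovalent nickel inserts into the C–I bond with retention of alkene geometry, the alkenyl group passes to trivalent chromium and adds to the aldehyde only, leaving the ketone and the aryl chloride; the chiral sulfonamide–oxazoline ligand on chromium selects the aldehyde face and should give the S carbinol, since the ring stereocentres are too remote to exert control.

Step 17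
Reactants: 25 (2S,3S,4S)-3-[(2S,3E)-5-{2,6-bis[(tert-butyldimethylsilyl)oxy]-3-chloro-4-methylphenyl}-2-hydroxy-3-methylpent-3-en-1-yl]-2,3,4-trimethylcyclohexan-1-one
Product: 26 (2S,3S,4S)-3-[(2S,3E)-5-(3-chloro-2,6-dihydroxy-4-methylphenyl)-2-hydroxy-3-methylpent-3-en-1-yl]-2,3,4-trimethylcyclohexan-1-one
Conditions: Bu4NF, AcOH, THF, 0 °C
Reagents that add atoms: none
Why: Fluoride cleavage of the two aryl silyl ethers, buffered with acetic acid so that neither phenoxide nor fluoride can enolise the ketone and epimerise C2.

Step 18
Reactants: 26 (2S,3S,4S)-3-[(2S,3E)-5-(3-chloro-2,6-dihydroxy-4-methylphenyl)-2-hydroxy-3-methylpent-3-en-1-yl]-2,3,4-trimethylcyclohexan-1-one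
Product: 27 5-chloro-2-hydroxy-3-{(2E,4S)-4-hydroxy-3-methyl-5-[(1S,2S,6S)-1,2,6-trimethyl-3-oxocyclohexyl]pent-2-en-1-yl}-6-methylcyclohexa-2,5-diene-1,4-dione (CNP0469571.3)
Conditions: ON(SO3K)2 (Fremy's salt), KH2PO4, H2O/acetone, rt
Reagents that add atoms: potassium nitrosodisulfonate, [O]N(S(=O)(=O)[O-])S(=O)(=O)[O-].[K+].[K+]
Why: Teuber oxidation: the nitrosodisulfonate radical oxidises the phenol to its phenoxyl radical and couples at the only free ring position, para to one hydroxyl, giving the hydroxy-p-quinone; the near-neutral buffer should spare the allylic alcohol and C2.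

## Compound list

1 | cis-2,6-dimethylcyclohexan-1-one (meso, 2R,6S) | C[C@@H]1CCC[C@H](C)C1=O | starting material
2 | lithium (S)-2,6-dimethylcyclohex-1-en-1-olate | [Li]OC1=C(C)CCC[C@@H]1C | intermediate
3 | (S)-[(2,6-dimethylcyclohex-1-en-1-yl)oxy]trimethylsilane | C[Si](C)(C)OC1=C(C)CCC[C@@H]1C | intermediate
4 | (S)-2,6-dimethylcyclohex-2-en-1-one | O=C1C(C)=CCC[C@@H]1C | intermediate
5 | (1S,6S)-1,2,6-trimethylcyclohex-2-en-1-ol | O[C@]1(C)C(C)=CCC[C@@H]1C | intermediate
6 | (S)-2,3,4-trimethylcyclohex-2-en-1-one | CC1=C(C)[C@@H](C)CCC1=O | intermediate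
7 | (1R,4S)-2,3,4-trimethylcyclohex-2-en-1-ol (OH cis to the C4 methyl) | CC1=C(C)[C@@H](C)CC[C@H]1O | intermediate
8 | 1-ethoxy-1-{[(1R,4S)-2,3,4-trimethylcyclohex-2-en-1-yl]oxy}ethene (ketene acetal) | CC1=C(C)[C@@H](C)CC[C@H]1OC(=C)OCC | intermediate
9 | ethyl 2-[(1S,6S)-1,2,6-trimethylcyclohex-2-en-1-yl]acetate | CCOC(=O)C[C@]1(C)C(C)=CCC[C@@H]1C | intermediate
10 | organoborane from 9: boron on C1 trans to the arm, side-chain oxygen as O-boryl (drawn as the BH2 forms) | BOCC[C@]1(C)[C@H](C)[C@@H](B)CC[C@@H]1C | intermediate
11 | (1S,2S,3S,4S)-3-(2-hydroxyethyl)-2,3,4-trimethylcyclohexan-1-ol | OCC[C@]1(C)[C@H](C)[C@@H](O)CC[C@@H]1C | intermediate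
12 | 2-[(1S,2S,6S)-1,2,6-trimethyl-3-oxocyclohexyl]acetaldehyde | O=CC[C@]1(C)[C@H](C)C(=O)CC[C@@H]1C | intermediate
13 | orcinol (5-methylbenzene-1,3-diol) | Cc1cc(O)cc(O)c1 | starting material
14 | 4-chloro-5-methylbenzene-1,3-diol | Cc1cc(O)cc(O)c1Cl | intermediate
15 | 1-chloro-2,4-bis(methoxymethoxy)-6-methylbenzene | COCOc1cc(C)c(Cl)c(OCOC)c1 | intermediate
16 | but-2-yn-1-ol | CC#CCO | starting material
17 | (E)-alkenylzirconocene chloride of but-2-yn-1-ol, oxygen bound to a second zirconocene chloride | C/C(=C\CO[Zr](Cl)(C1C=CC=C1)C1C=CC=C1)[Zr](Cl)(C1C=CC=C1)C1C=CC=C1 | intermediate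
18 | (E)-3-iodobut-2-en-1-ol | C/C(I)=C\CO | intermediate
19 | (E)-1-bromo-3-iodobut-2-ene | C/C(I)=C\CBr | intermediate
20 | [3-chloro-2,6-bis(methoxymethoxy)-4-methylphenyl]lithium | [Li]c1c(OCOC)cc(C)c(Cl)c1OCOC | intermediate
21 | [3-chloro-2,6-bis(methoxymethoxy)-4-methylphenyl]copper | [Cu]c1c(OCOC)cc(C)c(Cl)c1OCOC | intermediate
22 | 1-chloro-3-[(2E)-3-iodobut-2-en-1-yl]-2,4-bis(methoxymethoxy)-6-methylbenzene | COCOc1cc(C)c(Cl)c(OCOC)c1C/C=C(\C)I | intermediate
23 | 4-chloro-2-[(2E)-3-iodobut-2-en-1-yl]-5-methylbenzene-1,3-diol | Cc1cc(O)c(C/C=C(\C)I)c(O)c1Cl | intermediate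
24 | {[4-chloro-2-[(2E)-3-iodobut-2-en-1-yl]-5-methyl-1,3-phenylene]bis(oxy)}bis[tert-butyl(dimethyl)silane] | Cc1cc(O[Si](C)(C)C(C)(C)C)c(C/C=C(\C)I)c(O[Si](C)(C)C(C)(C)C)c1Cl | intermediate
25 | (2S,3S,4S)-3-[(2S,3E)-5-{2,6-bis[(tert-butyldimethylsilyl)oxy]-3-chloro-4-methylphenyl}-2-hydroxy-3-methylpent-3-en-1-yl]-2,3,4-trimethylcyclohexan-1-one | Cc1cc(O[Si](C)(C)C(C)(C)C)c(C/C=C(\C)[C@@H](O)C[C@]2(C)[C@H](C)C(=O)CC[C@@H]2C)c(O[Si](C)(C)C(C)(C)C)c1Cl | intermediate
26 | (2S,3S,4S)-3-[(2S,3E)-5-(3-chloro-2,6-dihydroxy-4-methylphenyl)-2-hydroxy-3-methylpent-3-en-1-yl]-2,3,4-trimethylcyclohexan-1-one | Cc1cc(O)c(C/C=C(\C)[C@@H](O)C[C@]2(C)[C@H](C)C(=O)CC[C@@H]2C)c(O)c1Cl | intermediate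
27 | 5-chloro-2-hydroxy-3-{(2E,4S)-4-hydroxy-3-methyl-5-[(1S,2S,6S)-1,2,6-trimethyl-3-oxocyclohexyl]pent-2-en-1-yl}-6-methylcyclohexa-2,5-diene-1,4-dione | CC1=C(Cl)C(=O)C(C/C=C(\C)[C@@H](O)C[C@]2(C)[C@H](C)C(=O)CC[C@@H]2C)=C(O)C1=O | target

## Step count and least certain steps

Total step count: 18. Longest linear sequence: 11 steps (steps 1 to 8, then 16 to 18). The aryl branch (steps 9, 10, 13, 14, 15) has five steps and the bromide branch (steps 11, 12) two.

**Step 6 (key step).**
- What may go wrong: ionisation of the allylic C1–O bond in the hot, weakly acidic medium, leading to elimination or to return of the oxygen at C3 with loss of the stereochemical information; and slow bond formation at C3, which is fully substituted and flanked by the C4 methyl group.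
- Fallback (replaces steps 3 to 8 and builds the quaternary centre by bringing the methyl group last): from enone 4, allylmagnesium bromide with CeCl3 would give (1S,6S)-2,6-dimethyl-1-(prop-2-en-1-yl)cyclohex-2-en-1-ol F1. Oxidative transposition with pyridinium chlorochromate would give (S)-2,4-dimethyl-3-(prop-2-en-1-yl)cyclohex-2-en-1-one F2. Me2CuLi with BF3·OEt2 should add methyl to C3 anti to the C4 methyl group to give lithium (3S,4S)-2,3,4-trimethyl-3-(prop-2-en-1-yl)cyclohex-1-en-1-olate F3, and protonation at low temperature from the face opposite the arm would give (2S,3S,4S)-2,3,4-trimethyl-3-(prop-2-en-1-yl)cyclohexan-1-one F4. Ozone would convert the terminal alkene into the ozonide 3-{[(1S,2S,6S)-1,2,6-trimethyl-3-oxocyclohexyl]methyl}-1,2,4-trioxolane F5, and PPh3 would reduce it to keto aldehyde 12.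

**Step 7.**
- What may go wrong: poor or reversed facial selectivity in the hydroboration (formation of the C2 epimer), because the two substituents on C3 differ only modestly in size; incomplete reduction of the hindered ester.
- Fallback with the opposite stereochemical demand: from ester 9, a peracid (mCPBA, NaHCO3), which should choose the same face as borane, would give ethyl 2-[(1S,6S)-2,3-epoxy-1,2,6-trimethylcyclohexyl]acetate F6 (oxirane oxygen cis to the arm in the case this fallback answers). A Lewis acid (BF3·OEt2 or LiClO4) would open the oxirane at the tertiary carbon, and a 1,2-hydride shift anti to the departing oxygen (Meinwald rearrangement) would place the C2 methyl cis to the arm, giving ethyl 2-[(1S,2S,6S)-1,2,6-trimethyl-3-oxocyclohexyl]acetate F7. LiAlH4 would then give diol 11 together with its C1 epimer (1R,2S,3S,4S)-3-(2-hydroxyethyl)-2,3,4-trimethylcyclohexan-1-ol F8, and step 8 converts both into 12. Ring contraction is the known competitor in such rearrangements.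

**Step 13.**
- What may go wrong: halogen–metal exchange at the alkenyl iodide, attack at the gamma-carbon of the allylic bromide, or homocoupling of the arylcopper.
- Fallback that forms the iodoalkene after the aryl–carbon bond: from 15, aryllithium 20 (made as in step 13) would be alkylated directly with 1-bromobut-2-yne, without copper so that SN2' attack to an allene is not favoured, giving 3-(but-2-yn-1-yl)-1-chloro-2,4-bis(methoxymethoxy)-6-methylbenzene F9. Syn-hydrozirconation with Cp2Zr(H)Cl should place zirconium on the methyl-bearing carbon, away from the bulky arylmethyl group, giving the alkenylzirconocene chloride F10, and iodine would convert it into 22.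

**Step 16.**
- What may go wrong: insufficient facial selectivity at the aldehyde, since the ligand is the only source of control and the two C2' epimers may be hard to separate.
- Fallback by oxidation and enone-selective asymmetric reduction: from 12 and 24, coupling without the chiral ligand would give 25 together with (2S,3S,4S)-3-[(2R,3E)-5-{2,6-bis[(tert-butyldimethylsilyl)oxy]-3-chloro-4-methylphenyl}-2-hydroxy-3-methylpent-3-en-1-yl]-2,3,4-trimethylcyclohexan-1-one F11. MnO2 would oxidise only the allylic alcohol of both to (2S,3S,4S)-3-[(3E)-5-{2,6-bis[(tert-butyldimethylsilyl)oxy]-3-chloro-4-methylphenyl}-3-methyl-2-oxopent-3-en-1-yl]-2,3,4-trimethylcyclohexan-1-one F12. The binaphthol-modified hydride Li[AlH(OEt)(1,1'-bi-2-naphtholate)] (BINAL-H, enantiomer chosen for the S alcohol) reduces conjugated ketones much faster than hindered dialkyl ketones at −100 °C and should return 25.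

## Further compounds

F1 | step 6 | (1S,6S)-2,6-dimethyl-1-(prop-2-en-1-yl)cyclohex-2-en-1-ol | O[C@]1(CC=C)C(C)=CCC[C@@H]1C
F2 | step 6 | (S)-2,4-dimethyl-3-(prop-2-en-1-yl)cyclohex-2-en-1-one | CC1=C(CC=C)[C@@H](C)CCC1=O
F3 | step 6 | lithium (3S,4S)-2,3,4-trimethyl-3-(prop-2-en-1-yl)cyclohex-1-en-1-olate | [Li]OC1=C(C)[C@@](C)(CC=C)[C@@H](C)CC1
F4 | step 6 | (2S,3S,4S)-2,3,4-trimethyl-3-(prop-2-en-1-yl)cyclohexan-1-one | C=CC[C@]1(C)[C@H](C)C(=O)CC[C@@H]1C
F5 | step 6 | 3-{[(1S,2S,6S)-1,2,6-trimethyl-3-oxocyclohexyl]methyl}-1,2,4-trioxolane (ozonide, mixture at the trioxolane carbon) | C1OC(C[C@]2(C)[C@H](C)C(=O)CC[C@@H]2C)OO1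
F6 | step 7 | ethyl 2-[(1S,6S)-2,3-epoxy-1,2,6-trimethylcyclohexyl]acetate, oxirane oxygen cis to the arm | CCOC(=O)C[C@]1(C)[C@]2(C)O[C@@H]2CC[C@@H]1C
F7 | step 7 | ethyl 2-[(1S,2S,6S)-1,2,6-trimethyl-3-oxocyclohexyl]acetate | CCOC(=O)C[C@]1(C)[C@H](C)C(=O)CC[C@@H]1C
F8 | step 7 | (1R,2S,3S,4S)-3-(2-hydroxyethyl)-2,3,4-trimethylcyclohexan-1-ol | OCC[C@]1(C)[C@H](C)[C@H](O)CC[C@@H]1C
F9 | step 13 | 3-(but-2-yn-1-yl)-1-chloro-2,4-bis(methoxymethoxy)-6-methylbenzene | COCOc1cc(C)c(Cl)c(OCOC)c1CC#CC
F10 | step 13 | chlorobis(cyclopentadienyl){(2E)-4-[3-chloro-2,6-bis(methoxymethoxy)-4-methylphenyl]but-2-en-2-yl}zirconium | COCOc1cc(C)c(Cl)c(OCOC)c1C/C=C(\C)[Zr](Cl)(C1C=CC=C1)C1C=CC=C1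
F11 | step 16 | (2S,3S,4S)-3-[(2R,3E)-5-{2,6-bis[(tert-butyldimethylsilyl)oxy]-3-chloro-4-methylphenyl}-2-hydroxy-3-methylpent-3-en-1-yl]-2,3,4-trimethylcyclohexan-1-one | Cc1cc(O[Si](C)(C)C(C)(C)C)c(C/C=C(\C)[C@H](O)C[C@]2(C)[C@H](C)C(=O)CC[C@@H]2C)c(O[Si](C)(C)C(C)(C)C)c1Cl
F12 | step 16 | (2S,3S,4S)-3-[(3E)-5-{2,6-bis[(tert-butyldimethylsilyl)oxy]-3-chloro-4-methylphenyl}-3-methyl-2-oxopent-3-en-1-yl]-2,3,4-trimethylcyclohexan-1-one | Cc1cc(O[Si](C)(C)C(C)(C)C)c(C/C=C(\C)C(=O)C[C@]2(C)[C@H](C)C(=O)CC[C@@H]2C)c(O[Si](C)(C)C(C)(C)C)c1Cl
A1 | alternative 1 | (S)-4-methyl-3-(prop-2-en-1-yl)cyclohex-2-en-1-one | C=CCC1=CC(=O)CC[C@@H]1C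
A2 | alternative 1 | (2R,3S,4S)-2,3,4-trimethyl-3-(prop-2-en-1-yl)cyclohexan-1-one | C=CC[C@]1(C)[C@@H](C)C(=O)CC[C@@H]1C
A3 | alternative 2 | 3-isopropoxy-4-[(2E,4S)-4-(tert-butyldimethylsilyloxy)-3-methyl-5-(ring B as its C1 ethylene ketal)pent-2-en-1-yl]cyclobut-3-ene-1,2-dione | CC(C)OC1=C(C/C=C(\C)[C@@H](O[Si](C)(C)C(C)(C)C)C[C@]2(C)[C@H](C)C3(OCCO3)CC[C@@H]2C)C(=O)C1=O
A4 | alternative 2 | 4-(1-chloroprop-1-en-2-yl)-4-hydroxy-3-isopropoxy-2-[the same chain as in A3]cyclobut-2-en-1-one (mixture at the new carbinol carbon) | CC(C)OC1=C(C/C=C(\C)[C@@H](O[Si](C)(C)C(C)(C)C)C[C@]2(C)[C@H](C)C3(OCCO3)CC[C@@H]2C)C(=O)C1(O)C(C)=CCl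
A5 | alternative 3 | 1,3-dimethoxy-5,6,9-trimethyl-2-oxabicyclo[3.3.1]nonane, ring-B configuration as in 12, anomer mixture at C3 of the bicycle | COC1C[C@]2(C)[C@H](C)[C@](OC)(O1)CC[C@@H]2C
A6 | alternative 3 | bicyclic methyl ketal of 25: 1-methoxy-5,6,9-trimethyl-2-oxabicyclo[3.3.1]nonane carrying the (E)-4-aryl-but-2-en-2-yl group exo at C3 (S at that carbon) | Cc1cc(O[Si](C)(C)C(C)(C)C)c(C/C=C(\C)[C@@H]2C[C@]3(C)[C@H](C)[C@](OC)(O2)CC[C@@H]3C)c(O[Si](C)(C)C(C)(C)C)c1Cl
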